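**Plan** (flavanone numbering: O1, C2, C3, C4, C4a, C5–C8, C8a; ring A = benzo ring, ring B = aryl group on C2, ring C = pyranone)
1. Retrosynthesis: both phenols are masked as MOM ethers; ring C is cut at the aryl ether bond O1–C8a, the chain at C4–C4a (aryl ketone) and at C2–C3, and the three aryl–prenyl bonds are cut last.
2. Enabling feature: C8a of ring A is ortho to the C4 ketone, so a fluorine on C8a is an activated leaving group, and O1 on C2 reaches C8a through a six-membered transition state.
3. Forward: the ring B ester is diprenylated, extended by a Claisen condensation (C2–C3) and reduced; the ring A fluoride is prenylated by directed lithiation; the two are joined at C4–C4a by aryllithium acylation of a Weinreb amide; ring C is closed and the MOM groups are removed.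
4. Stereochemistry: C2 is set as the (S) carbinol by Noyori asymmetric transfer hydrogenation (step 4); the ring closure makes the O1–C8a bond and never breaks the C2–O1 bond, so (S) is carried into (2S).

Key step: step 8

Remark on the chemistry: prenylzinc bromide (Me2C=CHCH2ZnBr) is taken as a preformed THF solution made from prenyl bromide and zinc.

**Step 1**
Reactants: 1 methyl 3,5-dibromo-4-hydroxybenzoate
Product: 2 methyl 3,5-dibromo-4-(methoxymethoxy)benzoate
Conditions: MOMCl, i-Pr2NEt, CH2Cl2, 0 °C to rt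
Reagents that add atoms: chloromethyl methyl ether (MOMCl), COCCl
Why: O-alkylation of the acidic 2,6-dibromophenol with the reactive α-chloro ether (MOM protection) should be clean, and the acetal withstands all later organometallic and basic steps.

**Step 2**
Reactants: 2 methyl 3,5-dibromo-4-(methoxymethoxy)benzoate
Product: 4 methyl 4-(methoxymethoxy)-3,5-bis(3-methylbut-2-en-1-yl)benzoate, via monoprenyl bromide 3 (not isolated)
Conditions: Me2C=CHCH2ZnBr (2.6 equiv), Pd(OAc)2 (2 mol %), CPhos (4 mol %), THF, rt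
Reagents that add atoms: prenylzinc bromide, CC(C)=CC[Zn]Br
Why: Twofold Negishi cross-coupling, in which zerovalent palladium inserts into each C–Br bond and the bulky dialkylbiarylphosphine steers reductive elimination to the unsubstituted allyl terminus, should give the linear prenyl groups while the organozinc leaves the ester and the acetal alone.

**Step 3**
Reactants: 4 methyl 4-(methoxymethoxy)-3,5-bis(3-methylbut-2-en-1-yl)benzoate
Product: 5 N-methoxy-3-[4-(methoxymethoxy)-3,5-bis(3-methylbut-2-en-1-yl)phenyl]-N-methyl-3-oxopropanamide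
Conditions: MeC(O)N(OMe)Me (2.2 equiv), LiN(i-Pr)2 (LDA, 2.2 equiv), THF, −78 °C; then 4, −78 to −20 °C; aq NH4Cl
Reagents that add atoms: N-methoxy-N-methylacetamide, CC(=O)N(C)OC
Why: Crossed Claisen condensation of the preformed amide enolate with the non-enolizable aryl ester forms C2–C3, and the β-keto amide is deprotonated as it forms, which protects it from a second attack.

**Step 4**
Reactants: 5 N-methoxy-3-[4-(methoxymethoxy)-3,5-bis(3-methylbut-2-en-1-yl)phenyl]-N-methyl-3-oxopropanamide
Product: 6 (3S)-3-hydroxy-N-methoxy-3-[4-(methoxymethoxy)-3,5-bis(3-methylbut-2-en-1-yl)phenyl]-N-methylpropanamide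
Conditions: RuCl[(S,S)-TsDPEN](p-cymene) (1 mol %), HCO2H/Et3N (5:2), DMF, 40 °C
Reagents that add atoms: none
Why: Noyori asymmetric transfer hydrogenation delivers hydride and proton through the outer-sphere six-membered transition state with the aryl ring under the η6-cymene, so the (S,S) ligand should give the (S) carbinol as it does for acetophenone-type ketones, and the trisubstituted alkenes, the amide and the acetal are not reduced.

**Step 5**
Reactants: 7 4-bromo-3-fluorophenol
Product: 8 1-bromo-2-fluoro-4-(methoxymethoxy)benzene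
Conditions: MOMCl, i-Pr2NEt, CH2Cl2, 0 °C to rt
Reagents that add atoms: chloromethyl methyl ether (MOMCl), COCCl
Why: MOM protection of the phenol by O-alkylation also installs the directing group needed for the next step.

**Step 6**
Reactants: 8 1-bromo-2-fluoro-4-(methoxymethoxy)benzene
Product: 10 1-bromo-2-fluoro-4-(methoxymethoxy)-3-(3-methylbut-2-en-1-yl)benzene, via aryllithium 9 (not isolated)
Conditions: LiN(i-Pr)2 (LDA), THF, −78 °C; then prenyl bromide, CuBr·SMe2 (10 mol %), −78 to −40 °C
Reagents that add atoms: prenyl bromide (1-bromo-3-methylbut-2-ene), CC(C)=CCBr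
Why: Directed ortho-metalation removes the hydrogen flanked by F and OMOM (the most acidic one, and the amide base does not exchange bromine), and the aryllithium should attack the primary carbon of prenyl bromide (copper-assisted SN2) while the cold keeps it from losing LiF.

**Step 7**
Reactants: 10 1-bromo-2-fluoro-4-(methoxymethoxy)-3-(3-methylbut-2-en-1-yl)benzene; 6 (3S)-3-hydroxy-N-methoxy-3-[4-(methoxymethoxy)-3,5-bis(3-methylbut-2-en-1-yl)phenyl]-N-methylpropanamide
Product: 14 (3S)-1-[2-fluoro-4-(methoxymethoxy)-3-(3-methylbut-2-en-1-yl)phenyl]-3-hydroxy-3-[4-(methoxymethoxy)-3,5-bis(3-methylbut-2-en-1-yl)phenyl]propan-1-one, via aryllithium 11 (not isolated), via magnesium alkoxide 12 (not isolated), via tetrahedral adduct 13 (not isolated)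
Conditions: 10, n-BuLi (1.2 equiv), THF, −78 °C; 6, t-BuMgCl (1.0 equiv), THF, −40 °C; aryllithium added to the alkoxide, −78 to −40 °C; aq NH4Cl
Reagents that add atoms: none
Why: Weinreb ketone synthesis, in which bromine–lithium exchange gives the aryllithium and this adds once to the N-methoxy-N-methylamide because the chelated adduct 13 does not collapse before the quench, forms C4–C4a with the hydroxyl masked in the flask as its magnesium alkoxide and the stereocentre uninvolved.

**Step 8**
Reactants: 14 (3S)-1-[2-fluoro-4-(methoxymethoxy)-3-(3-methylbut-2-en-1-yl)phenyl]-3-hydroxy-3-[4-(methoxymethoxy)-3,5-bis(3-methylbut-2-en-1-yl)phenyl]propan-1-one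
Product: 16 (2S)-7-(methoxymethoxy)-2-[4-(methoxymethoxy)-3,5-bis(3-methylbut-2-en-1-yl)phenyl]-8-(3-methylbut-2-en-1-yl)-2,3-dihydro-4H-chromen-4-one, via lithium alkoxide 15 (not isolated)
Conditions: LiN(SiMe3)2 (LiHMDS, 1.0 equiv), THF, −78 °C; DMPU, −78 to 0 °C; pH 7 buffer
Reagents that add atoms: none
Why: LiHMDS deprotonates the C2 hydroxyl first, and the lithium alkoxide 15 adds through O1 to C8a, the fluorine-bearing carbon of ring A ortho to the C4 ketone, so that the negative charge of the Meisenheimer-type transition structure is taken up by C4a and the C4 carbonyl before fluoride leaves as LiF (addition–elimination, SNAr). The closest known reaction type is the intramolecular SNAr etherification of ortho-fluoroaryl ketones by tethered alkoxides that is used to make chroman-4-ones. Ring C closes in the six-membered mode, formally a 6-endo-trig attack on the C4a=C8a bond of the vinylogous acyl fluoride O=C4–C4a=C8a–F, and since no other ring size is within reach only C8a can be attacked. No stereocentre is formed: C2 was set in step 4 and its C–O bond is not broken, so the (S) carbinol should become (2S) with retention. The selectivity needed is cyclization over retro-aldol cleavage, over elimination to the chalcone and over enolization of the product, and it is secured by working with the kinetic lithium aldolate at low temperature, by using no more than one equivalent of base (the LiF formed is not basic) and by the high effective molarity of the ortho-fluoro ketone.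

**Step 9**
Reactants: 16 (2S)-7-(methoxymethoxy)-2-[4-(methoxymethoxy)-3,5-bis(3-methylbut-2-en-1-yl)phenyl]-8-(3-methylbut-2-en-1-yl)-2,3-dihydro-4H-chromen-4-one
Product: 19 sophoranone, (2S)-7-hydroxy-2-[4-hydroxy-3,5-bis(3-methylbut-2-en-1-yl)phenyl]-8-(3-methylbut-2-en-1-yl)-2,3-dihydro-4H-chromen-4-one, via 7-MOM monoether 17 (not isolated), via 4'-MOM monoether 18 (not isolated)
Conditions: HCl (3 M aq)/MeOH, rt
Reagents that add atoms: none
Why: Acid-catalysed methanolysis of the two MOM acetals should free both phenols, since dilute acid at room temperature neither enolizes C3 nor opens ring C (C2 stays S) and is too mild to cyclize the prenyl groups onto the phenols.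

**Compound list**
1 | methyl 3,5-dibromo-4-hydroxybenzoate | COC(=O)c1cc(Br)c(O)c(Br)c1 | starting material
2 | methyl 3,5-dibromo-4-(methoxymethoxy)benzoate | COCOc1c(Br)cc(cc1Br)C(=O)OC | intermediate
3 | methyl 3-bromo-4-(methoxymethoxy)-5-(3-methylbut-2-en-1-yl)benzoate (formed in the flask) | COCOc1c(Br)cc(cc1CC=C(C)C)C(=O)OC | intermediate
4 | methyl 4-(methoxymethoxy)-3,5-bis(3-methylbut-2-en-1-yl)benzoate | COCOc1c(CC=C(C)C)cc(cc1CC=C(C)C)C(=O)OC | intermediate
5 | N-methoxy-3-[4-(methoxymethoxy)-3,5-bis(3-methylbut-2-en-1-yl)phenyl]-N-methyl-3-oxopropanamide | COCOc1c(CC=C(C)C)cc(cc1CC=C(C)C)C(=O)CC(=O)N(C)OC | intermediate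
6 | (3S)-3-hydroxy-N-methoxy-3-[4-(methoxymethoxy)-3,5-bis(3-methylbut-2-en-1-yl)phenyl]-N-methylpropanamide | COCOc1c(CC=C(C)C)cc(cc1CC=C(C)C)[C@@H](O)CC(=O)N(C)OC | intermediate
7 | 4-bromo-3-fluorophenol | Oc1ccc(Br)c(F)c1 | starting material
8 | 1-bromo-2-fluoro-4-(methoxymethoxy)benzene | COCOc1ccc(Br)c(F)c1 | intermediate
9 | [3-bromo-2-fluoro-6-(methoxymethoxy)phenyl]lithium (formed in the flask) | COCOc1ccc(Br)c(F)c1[Li] | intermediate
10 | 1-bromo-2-fluoro-4-(methoxymethoxy)-3-(3-methylbut-2-en-1-yl)benzene | COCOc1ccc(Br)c(F)c1CC=C(C)C | intermediate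
11 | [2-fluoro-4-(methoxymethoxy)-3-(3-methylbut-2-en-1-yl)phenyl]lithium (formed in the flask) | COCOc1ccc([Li])c(F)c1CC=C(C)C | intermediate
12 | chloromagnesium alkoxide of 6, (S) (formed in the flask) | COCOc1c(CC=C(C)C)cc(cc1CC=C(C)C)[C@@H](O[Mg]Cl)CC(=O)N(C)OC | intermediate
13 | tetrahedral adduct of 11 and 12, lithium N-methoxy-N-methyl hemiaminal alkoxide, (3S), new carbon centre undefined (formed in the flask) | COCOc1ccc(C(O[Li])(N(C)OC)C[C@H](O[Mg]Cl)c2cc(CC=C(C)C)c(OCOC)c(CC=C(C)C)c2)c(F)c1CC=C(C)C | intermediate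
14 | (3S)-1-[2-fluoro-4-(methoxymethoxy)-3-(3-methylbut-2-en-1-yl)phenyl]-3-hydroxy-3-[4-(methoxymethoxy)-3,5-bis(3-methylbut-2-en-1-yl)phenyl]propan-1-one | COCOc1ccc(C(=O)C[C@H](O)c2cc(CC=C(C)C)c(OCOC)c(CC=C(C)C)c2)c(F)c1CC=C(C)C | intermediate
15 | lithium alkoxide of 14, (S) (formed in the flask) | COCOc1ccc(C(=O)C[C@H](O[Li])c2cc(CC=C(C)C)c(OCOC)c(CC=C(C)C)c2)c(F)c1CC=C(C)C | intermediate
16 | (2S)-7-(methoxymethoxy)-2-[4-(methoxymethoxy)-3,5-bis(3-methylbut-2-en-1-yl)phenyl]-8-(3-methylbut-2-en-1-yl)-2,3-dihydro-4H-chromen-4-one | CC(C)=CCc1cc([C@@H]2CC(=O)c3ccc(OCOC)c(CC=C(C)C)c3O2)cc(CC=C(C)C)c1OCOC | intermediate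
17 | (2S)-2-[4-hydroxy-3,5-bis(3-methylbut-2-en-1-yl)phenyl]-7-(methoxymethoxy)-8-(3-methylbut-2-en-1-yl)-2,3-dihydro-4H-chromen-4-one (formed in the flask) | CC(C)=CCc1cc([C@@H]2CC(=O)c3ccc(OCOC)c(CC=C(C)C)c3O2)cc(CC=C(C)C)c1O | intermediate
18 | (2S)-7-hydroxy-2-[4-(methoxymethoxy)-3,5-bis(3-methylbut-2-en-1-yl)phenyl]-8-(3-methylbut-2-en-1-yl)-2,3-dihydro-4H-chromen-4-one (formed in the flask) | CC(C)=CCc1cc([C@@H]2CC(=O)c3ccc(O)c(CC=C(C)C)c3O2)cc(CC=C(C)C)c1OCOC | intermediate
19 | sophoranone, (2S)-7-hydroxy-2-[4-hydroxy-3,5-bis(3-methylbut-2-en-1-yl)phenyl]-8-(3-methylbut-2-en-1-yl)-2,3-dihydro-4H-chromen-4-one | CC(C)=CCc1cc([C@@H]2CC(=O)c3ccc(O)c(CC=C(C)C)c3O2)cc(CC=C(C)C)c1O | target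

**Total step count:** 9
**Longest linear sequence:** 7 steps (steps 1, 2, 3, 4, 7, 8, 9)

**Steps most likely to fail**

Step 8. The lithium aldolate may cleave by retro-aldol reaction and recombine, which would erode the C2 configuration. It may also eliminate to the chalcone, or the closed flavanone may be enolized and reopened. The fallback sets out from 14 and comes back at 16, and it takes the ketone away before the ring is closed, so none of these pathways exists. NaBH4 in MeOH at 0 °C should reduce 14 to (3S)-1-[2-fluoro-4-(methoxymethoxy)-3-(3-methylbut-2-en-1-yl)phenyl]-3-[4-(methoxymethoxy)-3,5-bis(3-methylbut-2-en-1-yl)phenyl]propane-1,3-diol F1 (both C1 epimers are used). NaH (2.5 equiv) in DMF at 80 °C converts it into the disodium dialkoxide F2, whose C3 alkoxide displaces the now unactivated fluoride in a thermal intramolecular SNAr; only the six-membered ring can form. This gives (2S)-7-(methoxymethoxy)-2-[4-(methoxymethoxy)-3,5-bis(3-methylbut-2-en-1-yl)phenyl]-8-(3-methylbut-2-en-1-yl)chroman-4-ol F3. MnO2 in CH2Cl2 at rt (benzylic alcohol oxidation) then gives 16.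

Step 7. The ortho-fluoroaryllithium may lose LiF on any warming (aryne formation), and the addition may stay incomplete because the unprotected magnesium alkoxide is poorly soluble or transfers a proton. The fallback sets out from 6 and 10 and comes back at 14; it uses a protected amide and a thermally robust arylmagnesium. TBSCl and imidazole in DMF at rt turn 6 into (3S)-3-[(tert-butyldimethylsilyl)oxy]-N-methoxy-3-[4-(methoxymethoxy)-3,5-bis(3-methylbut-2-en-1-yl)phenyl]-N-methylpropanamide F4. i-PrMgCl·LiCl in THF at 0 °C converts 10 by bromine–magnesium exchange into [2-fluoro-4-(methoxymethoxy)-3-(3-methylbut-2-en-1-yl)phenyl]magnesium chloride F5. This adds to F4 at 0 °C to rt to give the chelated magnesium hemiaminal adduct F6 and, after aqueous NH4Cl, (3S)-3-[(tert-butyldimethylsilyl)oxy]-1-[2-fluoro-4-(methoxymethoxy)-3-(3-methylbut-2-en-1-yl)phenyl]-3-[4-(methoxymethoxy)-3,5-bis(3-methylbut-2-en-1-yl)phenyl]propan-1-one F7. HF·pyridine in THF at 0 °C (non-basic desilylation, no β-elimination) then gives 14.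

Step 2. Allylic transposition at palladium may give branched 1,1-dimethylallyl isomers, and the sequence may stall after the first coupling next to the OMOM group. The fallback sets out from 2 and comes back at 4; it removes the regiochemical question by coupling an unsubstituted allyl group and building the prenyl terminus afterwards. Allyltributylstannane with Pd(PPh3)4 in DMF at 100 °C (twofold Stille coupling) should give, through methyl 3-bromo-4-(methoxymethoxy)-5-(prop-2-en-1-yl)benzoate F8, methyl 4-(methoxymethoxy)-3,5-di(prop-2-en-1-yl)benzoate F9. Twofold cross-metathesis with 2-methylbut-2-ene (second-generation Grubbs catalyst, RuCl2(=CHPh)(H2IMes)(PCy3), CH2Cl2, 40 °C) then gives, through methyl 4-(methoxymethoxy)-3-(3-methylbut-2-en-1-yl)-5-(prop-2-en-1-yl)benzoate F10, compound 4.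

**Further compounds**
F1 | step 8 | (3S)-1-[2-fluoro-4-(methoxymethoxy)-3-(3-methylbut-2-en-1-yl)phenyl]-3-[4-(methoxymethoxy)-3,5-bis(3-methylbut-2-en-1-yl)phenyl]propane-1,3-diol (C1 epimers) | COCOc1ccc(C(O)C[C@H](O)c2cc(CC=C(C)C)c(OCOC)c(CC=C(C)C)c2)c(F)c1CC=C(C)C
F2 | step 8 | disodium dialkoxide of F1 | COCOc1ccc(C(O[Na])C[C@H](O[Na])c2cc(CC=C(C)C)c(OCOC)c(CC=C(C)C)c2)c(F)c1CC=C(C)C
F3 | step 8 | (2S)-7-(methoxymethoxy)-2-[4-(methoxymethoxy)-3,5-bis(3-methylbut-2-en-1-yl)phenyl]-8-(3-methylbut-2-en-1-yl)chroman-4-ol (C4 epimers) | CC(C)=CCc1cc([C@@H]2CC(O)c3ccc(OCOC)c(CC=C(C)C)c3O2)cc(CC=C(C)C)c1OCOC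
F4 | step 7 | (3S)-3-[(tert-butyldimethylsilyl)oxy]-N-methoxy-3-[4-(methoxymethoxy)-3,5-bis(3-methylbut-2-en-1-yl)phenyl]-N-methylpropanamide | COCOc1c(CC=C(C)C)cc(cc1CC=C(C)C)[C@@H](O[Si](C)(C)C(C)(C)C)CC(=O)N(C)OC
F5 | step 7 | [2-fluoro-4-(methoxymethoxy)-3-(3-methylbut-2-en-1-yl)phenyl]magnesium chloride | COCOc1ccc([Mg]Cl)c(F)c1CC=C(C)C
F6 | step 7 | chloromagnesium hemiaminal adduct of F5 and F4, (3S), new carbon centre undefined | COCOc1ccc(C(O[Mg]Cl)(N(C)OC)C[C@H](O[Si](C)(C)C(C)(C)C)c2cc(CC=C(C)C)c(OCOC)c(CC=C(C)C)c2)c(F)c1CC=C(C)C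
F7 | step 7 | (3S)-3-[(tert-butyldimethylsilyl)oxy]-1-[2-fluoro-4-(methoxymethoxy)-3-(3-methylbut-2-en-1-yl)phenyl]-3-[4-(methoxymethoxy)-3,5-bis(3-methylbut-2-en-1-yl)phenyl]propan-1-one | COCOc1ccc(C(=O)C[C@H](O[Si](C)(C)C(C)(C)C)c2cc(CC=C(C)C)c(OCOC)c(CC=C(C)C)c2)c(F)c1CC=C(C)C
F8 | step 2 | methyl 3-bromo-4-(methoxymethoxy)-5-(prop-2-en-1-yl)benzoate | COCOc1c(Br)cc(cc1CC=C)C(=O)OC
F9 | step 2 | methyl 4-(methoxymethoxy)-3,5-di(prop-2-en-1-yl)benzoate | COCOc1c(CC=C)cc(cc1CC=C)C(=O)OC
F10 | step 2 | methyl 4-(methoxymethoxy)-3-(3-methylbut-2-en-1-yl)-5-(prop-2-en-1-yl)benzoate | COCOc1c(CC=C)cc(cc1CC=C(C)C)C(=O)OC
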